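**Retrosyn­thetic overview**
1. The C18 aldehyde comes from chemoselective oxidation of the 6α,8α,18‑triol. The C12–C13 bond comes from a Ni‑catalysed reductive coupling (C12 alkyl radical) of a C16 bromo‑triol decalin with a C9 (R)‑bromobutenyl butenolide.
2. The 8α‑OH comes from MHAT hydration of the Δ8(17) alkene: the C8 radical takes up O2 from the α face.
3. Key disconnection: C4–C5 and C9–C10 form in one titanocene(III) radical cascade of an acyclic epoxy‑diene. The initiator is a 2‑methyl‑2‑alkyloxirane, which gives C18–O and no C3–O. Ring A closes first and ring B second. The C6 carbinol is the only stereocentre present and relays to C4, C5, C9 and C10.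
4. The acyclic chain comes from hept‑1‑en‑6‑yne, CH2O, a propargyl unit (asymmetric propargylation sets C6) and oxirane. Both E‑trisubstituted alkenes are made by carboalumination, and the oxirane by Wacker oxidation then Corey–Chaykovsky reaction.
5. The butenolide ring is closed separately before the coupling. It comes from pent‑3‑yn‑1‑ol and methyl propiolate: asymmetric alkynylation sets C16, followed by methylcuprate addition and lactonisation.

Assumption: labdane labels are used (C1–C16; C17 on C8, C18 = 4α, C19 = 4β, C20 on C10; butenolide positions given as furanone locants); the catalyst antipodes named are those expected by analogy to give the drawn configuration, the mirror‑image catalysts being equally available; the five starting materials are catalogue chemicals.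

**Step 1**
Reactants: 1 hept-1-en-6-yne
Product: 4 (2E)-3-methylocta-2,7-dien-1-ol, via alkenylalane 2 (not isolated), via lithium alanate 3 (not isolated)
Conditions: Me3Al (2 equiv), Cp2ZrCl2 (0.25 equiv), CH2Cl2, 0 °C→rt; evaporate; n‑BuLi (1 equiv), hexane/THF, 0 °C; (CH2O)n, rt; aq HCl
Reagents that add atoms: trimethylaluminium C[Al](C)C; paraformaldehyde (as formaldehyde) C=O; n‑butyllithium [Li]CCCC (only in intermediate 3)
Why: Negishi Zr‑catalysed syn‑carboalumination is far faster on the terminal alkyne than on the monosubstituted alkene and puts Me on the internal carbon, and the ate complex is hydroxymethylated with retention, giving the pure E trisubstituted alkene.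

**Step 2**
Reactants: 4 (2E)-3-methylocta-2,7-dien-1-ol
Product: 5 (2E)-3-methylocta-2,7-dienal
Conditions: activated MnO2 (15 equiv), CH2Cl2, rt
Reagents that add atoms: none
Why: MnO2 allylic oxidation touches only the allylic alcohol and leaves the E geometry and the terminal alkene intact.

**Step 3**
Reactants: 6 3-bromoprop-1-yne (propargyl bromide)
Product: 8 2-(propa-1,2-dien-1-yl)-4,4,5,5-tetramethyl-1,3,2-dioxaborolane, via allenylmagnesium bromide 7 (not isolated)
Conditions: Mg, HgCl2 (1 mol %), Et2O, 0 °C; i‑PrOBpin, −78 °C→rt; HCl·Et2O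
Reagents that add atoms: magnesium [Mg] (only in intermediate 7); 2‑isopropoxy‑4,4,5,5‑tetramethyl‑1,3,2‑dioxaborolane CC(C)OB1OC(C)(C)C(C)(C)O1
Why: Grignard formation from propargyl bromide gives the allenyl reagent, and borylation delivers the thermodynamically preferred allenylboronate.

**Step 4**
Reactants: 5 (2E)-3-methylocta-2,7-dienal; 8 2-(propa-1,2-dien-1-yl)-4,4,5,5-tetramethyl-1,3,2-dioxaborolane
Product: 10 (4S,5E)-6-methylundeca-5,10-dien-1-yn-4-ol, via pinacol borate ester 9 (not isolated)
Conditions: (S)‑TRIP phosphoric acid (10 mol %), 4 Å MS, toluene, −20 °C; aq NaHCO3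
Reagents that add atoms: none
Why: In this chiral‑phosphoric‑acid‑catalysed propargylboration the allenylboronate reacts through a closed six‑membered SE2′ transition state whose boronate oxygen is hydrogen‑bonded to the catalyst, so one enal face is attacked and C6 is set as S with exclusive 1,2‑addition.

**Step 5**
Reactants: 10 (4S,5E)-6-methylundeca-5,10-dien-1-yn-4-ol; 11 oxirane
Product: 14 (3E,6S,7E)-4,8-dimethyltrideca-3,7,12-triene-1,6-diol, via alkenylalane alkoxide 12 (not isolated), via lithium alanate 13 (not isolated)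
Conditions: Me3Al (3.5 equiv), Cp2ZrCl2 (0.3 equiv), CH2Cl2, 0 °C→rt; evaporate; n‑BuLi (2.1 equiv), THF/hexane, −78→0 °C; oxirane (3 equiv), 0 °C→rt; aq HCl/Rochelle salt
Reagents that add atoms: trimethylaluminium C[Al](C)C; n‑butyllithium [Li]CCCC (only in intermediate 13)
Why: In this second Negishi carboalumination the carbinol is masked in situ as its aluminium alkoxide, and the derived alanate opens oxirane with retention, which builds the E C8=C9 alkene and C11–C12 in one flask without touching C6.

**Step 6**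
Reactants: 14 (3E,6S,7E)-4,8-dimethyltrideca-3,7,12-triene-1,6-diol
Product: 15 (6E,8S,10E)-8,13-dihydroxy-6,10-dimethyltrideca-6,10-dien-2-one
Conditions: PdCl2 (10 mol %), Cu(OAc)2·H2O (20 mol %), O2 (1 atm), DMA/H2O 7:1, rt
Reagents that add atoms: water O
Why: In the Tsuji–Wacker oxidation only the monosubstituted alkene binds Pd(II), and the acetate‑buffered medium keeps the acid‑labile allylic carbinol from ionising.

**Step 7**
Reactants: 15 (6E,8S,10E)-8,13-dihydroxy-6,10-dimethyltrideca-6,10-dien-2-one
Product: 16 (3E,6S,7E)-4,8-dimethyl-11-(2-methyloxiran-2-yl)undeca-3,7-diene-1,6-diol (1:1 at the oxirane carbon)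
Conditions: Me3S+ I− (3.5 equiv), NaH (3.5 equiv), DMSO/THF, 0 °C→rt
Reagents that add atoms: trimethylsulfonium iodide C[S+](C)C.[I-]
Why: Corey–Chaykovsky methylene transfer to the methyl ketone adds C18, and the new oxirane carbon forms unselectively, which does not matter because it becomes a planar radical in step 8.

**Step 8 (key step)**
Reactants: 16 (3E,6S,7E)-4,8-dimethyl-11-(2-methyloxiran-2-yl)undeca-3,7-diene-1,6-diol
Product: 19 13,14,15,16-tetranorlabd-8(17)-ene-6α,12,18-triol (4α-CH2OH; 4β-Me; 5α-H; 9α-H; 10β-Me), via bis(trimethylsilyl) ether 17 (not isolated), via cyclised tris(trimethylsilyl) ether 18 (not isolated)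
Conditions: TMSCl (7 equiv), 2,4,6‑collidine (10 equiv), THF, rt, 30 min; added over 2 h to Cp2TiCl2 (0.3 equiv), Mn dust (8 equiv), degassed THF (final 0.01 M), rt, 16 h; filter; K2CO3 (cat.), MeOH, 0 °C→rt
Reagents that add atoms: chlorotrimethylsilane C[Si](C)(C)Cl (only in intermediates 17 and 18)
Why: Proposed new method: Cp2TiCl opens the 2,2‑disubstituted oxirane homolytically (Nugent–RajanBabu opening) to a planar tertiary C4 radical bearing CH2OTi that is too hindered to be trapped by a second Ti(III), so it adds 6‑endo to C5 and the resulting C10 radical adds 6‑endo to C9 through a chair–chair array (E alkenes give the trans ring fusion and the equatorial C9 chain), the C6 silyloxy group staying equatorial because an axial one would be syn‑pentane to both C19 and C20, the bulkier CH2OTi arm taking the equatorial 4α site, and the C8 radical giving up a C17 hydrogen to Ti(III) to leave the exocyclic alkene; the closest known reaction type is the titanocene(III)‑catalysed radical cyclisation of 2,3‑epoxypolyprenes, extended here to an exo‑methylene‑type epoxide initiator and to stereo‑relay from a single carbinol centre.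

**Step 9**
Reactants: 19 13,14,15,16-tetranorlabd-8(17)-ene-6α,12,18-triol
Product: 20 12-bromo-13,14,15,16-tetranorlabd-8(17)-ene-6α,18-diol
Conditions: CBr4 (1.1 equiv), PPh3 (1.15 equiv), CH2Cl2, −30→0 °C
Reagents that add atoms: tetrabromomethane BrC(Br)(Br)Br
Why: In this Appel reaction under kinetic control only the unhindered primary C12 alkoxyphosphonium is displaced, the neopentyl C18–OH and the hindered secondary C6–OH being much slower, and it is run before C8–OH exists so that no tetrahydrofuran can close.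

**Step 10**
Reactants: 20 12-bromo-13,14,15,16-tetranorlabd-8(17)-ene-6α,18-diol
Product: 22 12-bromo-13,14,15,16-tetranorlabdane-6α,8α,18-triol, via 8α-hydroperoxide 21 (not isolated)
Conditions: Mn(dpm)3 (10 mol %), PhSiH3 (2.5 equiv), O2 (1 atm), i‑PrOH/CH2Cl2, 0 °C; then P(OEt)3, rt
Reagents that add atoms: dioxygen O=O
Why: In the Mukaiyama (MHAT) hydration H· adds to C17, and the tertiary C8 radical is captured by O2 from the α face opposite the axial C20 methyl, which sets 8α‑OH and 8β‑Me; any endocyclic alkene isomer carried over from step 8 gives the same radical.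

**Step 11**
Reactants: 23 pent-3-yn-1-ol
Product: 25 (3E)-4-bromopent-3-en-1-ol, via alkenylzirconocene 24 (not isolated)
Conditions: Cp2ZrHCl (2.5 equiv), THF, rt→40 °C; NBS (1.2 equiv), 0 °C
Reagents that add atoms: N‑bromosuccinimide O=C1CCC(=O)N1Br; zirconocene chloride hydride [H][Zr](Cl)(C1C=CC=C1)C1C=CC=C1 (Zr only in intermediate 24)
Why: Schwartz hydrozirconation is a syn addition, equilibration with excess reagent places Zr on the methyl‑bearing carbon, and bromodezirconation proceeds with retention to fix the E geometry of the future C13=C14 alkene.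

**Step 12**
Reactants: 25 (3E)-4-bromopent-3-en-1-ol
Product: 26 (3E)-4-bromopent-3-enal
Conditions: Dess–Martin periodinane (1.2 equiv), CH2Cl2, 0 °C; short silica plug; used at once
Reagents that add atoms: none
Why: Dess–Martin oxidation is mild and base‑free, so the β,γ‑unsaturated aldehyde does not slip into conjugation.

**Step 13**
Reactants: 26 (3E)-4-bromopent-3-enal; 27 methyl prop-2-ynoate
Product: 29 methyl (4R,6E)-7-bromo-4-hydroxyoct-6-en-2-ynoate, via methylzinc acetylide 28 (not isolated)
Conditions: (S,S)‑ProPhenol (20 mol %), Me2Zn (3 equiv), Ph3P=O (40 mol %), toluene, 0–4 °C; aq NH4Cl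
Reagents that add atoms: dimethylzinc C[Zn]C (only in intermediate 28)
Why: In the dinuclear zinc–ProPhenol asymmetric alkynylation the chiral Zn2 pocket binds the aldehyde and the acetylide together and delivers the propiolate to one face, setting C16 as R.

**Step 14**
Reactants: 29 methyl (4R,6E)-7-bromo-4-hydroxyoct-6-en-2-ynoate
Product: 31 (5R)-5-[(2E)-3-bromobut-2-en-1-yl]-4-methylfuran-2(5H)-one, via Z-hydroxy enoate 30 (not isolated)
Conditions: Me2CuLi (2.5 equiv, from MeLi/CuI), THF/Et2O, −78 °C; sat. NH4Cl, −78 °C→rt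
Reagents that add atoms: lithium dimethylcuprate [Li+].C[Cu-]C (from methyllithium [Li]C and copper(I) iodide [Cu]I)
Why: Syn conjugate carbocupration of the ynoate places the methyl on the β carbon and the carbinol cis to the ester, so the Z‑hydroxy enoate lactonises on quench; the vinyl bromide is inert at −78 °C and C16 is untouched.

**Step 15**
Reactants: 22 12-bromo-13,14,15,16-tetranorlabdane-6α,8α,18-triol; 31 (5R)-5-[(2E)-3-bromobut-2-en-1-yl]-4-methylfuran-2(5H)-one
Product: 32 (13E,16R)-6α,8α,18-triol with the full target skeleton (CH2OH in place of CHO at C4α)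
Conditions: NiBr2·glyme (10 mol %), 4,4′‑di‑tert‑butyl‑2,2′‑bipyridine (10 mol %), Mn powder (3 equiv), NaI (0.5 equiv), DMA, 25–35 °C; 31 (1.3 equiv); no added base
Reagents that add atoms: none
Why: In this nickel‑catalysed reductive cross‑electrophile coupling the vinyl bromide adds oxidatively with retention while the alkyl bromide enters as the primary C12 radical, so the three free hydroxyls and the butenolide are tolerated, and the absence of base keeps C8–OH from displacing bromide and keeps C16 from epimerising.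

**Step 16**
Reactants: 32 (13E,16R)-6α,8α,18-triol with the full target skeleton
Product: 33 CNP0143336.1 (target; 4R,5R,6S,8R,9R,10S,13E,16R)
Conditions: TEMPO (0.2 equiv), PhI(OAc)2 (1.05 equiv), CH2Cl2, 0 °C→rt, stopped at full conversion
Reagents that add atoms: none
Why: The TEMPO/oxoammonium oxidation selects the primary C18–OH over the hindered secondary and the tertiary alcohols, and limiting the oxidant avoids further oxidation through the lactol to the 18,6‑lactone.

**Compound list**
1 | hept-1-en-6-yne | C=CCCCC#C | starting material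
2 | [(1E)-2-methylhepta-1,6-dien-1-yl]dimethylalane | C=CCCC/C(C)=C/[Al](C)C | intermediate
3 | lithium butyl(dimethyl)[(1E)-2-methylhepta-1,6-dien-1-yl]aluminate | [Li+].C=CCCC/C(C)=C/[Al-](C)(C)CCCC | intermediate
4 | (2E)-3-methylocta-2,7-dien-1-ol | C=CCCC/C(C)=C/CO | intermediate
5 | (2E)-3-methylocta-2,7-dienal | C=CCCC/C(C)=C/C=O | intermediate
6 | 3-bromoprop-1-yne | BrCC#C | starting material
7 | allenylmagnesium bromide | C=C=C[Mg]Br | intermediate
8 | allenylboronic acid pinacol ester | C=C=CB1OC(C)(C)C(C)(C)O1 | intermediate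
9 | pinacol borate ester of 10 | C#CC[C@H](OB1OC(C)(C)C(C)(C)O1)/C=C(\C)CCCC=C | intermediate
10 | (4S,5E)-6-methylundeca-5,10-dien-1-yn-4-ol | C#CC[C@H](O)/C=C(\C)CCCC=C | intermediate
11 | oxirane | C1CO1 | starting material
12 | (E)-alkenyl(dimethyl)alane, C6 O‑dimethylaluminium alkoxide | C[Al](C)/C=C(\C)C[C@H](O[Al](C)C)/C=C(\C)CCCC=C | intermediate
13 | lithium butyl alanate of 12 | [Li+].CCCC[Al-](C)(C)/C=C(\C)C[C@H](O[Al](C)C)/C=C(\C)CCCC=C | intermediate
14 | (3E,6S,7E)-4,8-dimethyltrideca-3,7,12-triene-1,6-diol | OCC/C=C(\C)C[C@H](O)/C=C(\C)CCCC=C | intermediate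
15 | (6E,8S,10E)-8,13-dihydroxy-6,10-dimethyltrideca-6,10-dien-2-one | OCC/C=C(\C)C[C@H](O)/C=C(\C)CCCC(C)=O | intermediate
16 | (3E,6S,7E)-4,8-dimethyl-11-(2-methyloxiran-2-yl)undeca-3,7-diene-1,6-diol (oxirane carbon 1:1) | OCC/C=C(\C)C[C@H](O)/C=C(\C)CCCC1(C)CO1 | intermediate
17 | bis(trimethylsilyl) ether of 16 | C[Si](C)(C)OCC/C=C(\C)C[C@H](O[Si](C)(C)C)/C=C(\C)CCCC1(C)CO1 | intermediate
18 | tris(trimethylsilyl) ether of 19 | C[Si](C)(C)OCC[C@@H]1[C@@]2(C)CCC[C@@](C)(CO[Si](C)(C)C)[C@@H]2[C@@H](O[Si](C)(C)C)CC1=C | intermediate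
19 | 13,14,15,16-tetranorlabd-8(17)-ene-6α,12,18-triol | OCC[C@@H]1[C@@]2(C)CCC[C@@](C)(CO)[C@@H]2[C@@H](O)CC1=C | intermediate
20 | 12-bromo-13,14,15,16-tetranorlabd-8(17)-ene-6α,18-diol | BrCC[C@@H]1[C@@]2(C)CCC[C@@](C)(CO)[C@@H]2[C@@H](O)CC1=C | intermediate
21 | 12-bromo-8α-hydroperoxy-13,14,15,16-tetranorlabdane-6α,18-diol | BrCC[C@@H]1[C@@]2(C)CCC[C@@](C)(CO)[C@@H]2[C@@H](O)C[C@@]1(C)OO | intermediate
22 | 12-bromo-13,14,15,16-tetranorlabdane-6α,8α,18-triol | BrCC[C@@H]1[C@@]2(C)CCC[C@@](C)(CO)[C@@H]2[C@@H](O)C[C@@]1(C)O | intermediate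
23 | pent-3-yn-1-ol | CC#CCCO | starting material
24 | (E)-alkenylzirconocene chloride, O‑zirconated (Cp drawn σ‑bonded) | C/C(=C\CCO[Zr](Cl)(C1C=CC=C1)C1C=CC=C1)[Zr](Cl)(C1C=CC=C1)C1C=CC=C1 | intermediate
25 | (3E)-4-bromopent-3-en-1-ol | C/C(Br)=C\CCO | intermediate
26 | (3E)-4-bromopent-3-enal | C/C(Br)=C\CC=O | intermediate
27 | methyl prop-2-ynoate | C#CC(=O)OC | starting material
28 | methyl 3-(methylzincio)prop-2-ynoate | C[Zn]C#CC(=O)OC | intermediate
29 | methyl (4R,6E)-7-bromo-4-hydroxyoct-6-en-2-ynoate | COC(=O)C#C[C@H](O)C/C=C(\C)Br | intermediate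
30 | methyl (2Z,4R,6E)-7-bromo-4-hydroxy-3-methylocta-2,6-dienoate | COC(=O)/C=C(/C)[C@H](O)C/C=C(\C)Br | intermediate
31 | (5R)-5-[(2E)-3-bromobut-2-en-1-yl]-4-methylfuran-2(5H)-one | CC1=CC(=O)O[C@@H]1C/C=C(\C)Br | intermediate
32 | (13E,16R)-6α,8α,18-triol (target with CH2OH at C4α) | CC1=CC(=O)O[C@@H]1C/C=C(\C)CC[C@@H]1[C@@]2(C)CCC[C@@](C)(CO)[C@@H]2[C@@H](O)C[C@@]1(C)O | intermediate
33 | CNP0143336.1 | CC1=CC(=O)O[C@@H]1C/C=C(\C)CC[C@@H]1[C@@]2(C)CCC[C@@](C)(C=O)[C@@H]2[C@@H](O)C[C@@]1(C)O | target

**Step count**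
Total step count: 16.
Longest linear sequence: 11 steps (1, 2, 4, 5, 6, 7, 8, 9, 10, 15, 16).

**Three steps most likely to fail**

*Step 8.* The risks are modest 4α/4β selectivity, because the equatorial CH2OTi arm lies peri to the C6 silyloxy group, and stalling at the monocycle.
- The fallback makes the oxygenated arm of the C4 radical branched, so that it can only sit equatorial. It sets out from ketone 15 and comes back at triol 19.
- Chloro(trimethylsilyl)methyllithium (ClCH2SiMe3/s‑BuLi, 3.5 equiv, THF, −78 °C→rt) converts 15 into the α,β‑epoxysilane F1.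
- The step‑8 protocol then runs through the transient bis(silyl ether) of the epoxysilane F2 and the cyclised tris(silyl ether) F3 to the 18‑(trimethylsilyl) triol F4. Here the C4 radical carried a CH(OTi)SiMe3 group, whose axial placement against C20 is prohibitive.
- KOt‑Bu in wet DMSO removes the carbinol silicon (protodesilylation of an α‑hydroxysilane) and gives 19.

*Step 15.* The risks are a slow reaction of the internal, α‑methyl vinyl bromide, homocoupling, and closure of the 8,12‑ether.
- The fallback replaces the reductive coupling by a preformed organozinc and a two‑electron Pd cycle. It sets out from bromo‑triol 22 and comes back at triol 32.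
- Persilylation (TMSOTf, 2,6‑lutidine) gives the tris(trimethylsilyl) ether bromide F5.
- Zinc insertion (Zn dust, LiCl, THF, 45 °C) gives the alkylzinc bromide F6.
- Negishi coupling with 31 (PdCl2(dppf), THF, rt) gives the coupled tris(silyl ether) F7.
- K2CO3/MeOH then releases 32.

*Step 16.* The risks are over‑oxidation through the lactol to the lactone, or incomplete primary/secondary selectivity on the final compound.
- The fallback settles the C18 oxidation level before the butenolide is present. It sets out from bromo‑triol 22 and comes back at target 33.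
- Excess TEMPO/PhI(OAc)2 (2.5 equiv) deliberately takes 22 to the 18,6α‑lactone F8.
- DIBAL‑H (2.2 equiv, CH2Cl2, −78 °C) stops at the hydroxy aldehyde (lactol tautomer) bromide F9.
- The step‑15 coupling of F9 with 31 gives 33 directly.

**Further compounds**
F1 | step 8 | (3E,6S,7E)-4,8-dimethyl-11-[2-methyl-3-(trimethylsilyl)oxiran-2-yl]undeca-3,7-diene-1,6-diol | OCC/C=C(\C)C[C@H](O)/C=C(\C)CCCC1(C)OC1[Si](C)(C)C
F2 | step 8 | bis(trimethylsilyl) ether of F1 | C[Si](C)(C)OCC/C=C(\C)C[C@H](O[Si](C)(C)C)/C=C(\C)CCCC1(C)OC1[Si](C)(C)C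
F3 | step 8 | tris(trimethylsilyl) ether of F4 | C[Si](C)(C)OCC[C@@H]1[C@@]2(C)CCC[C@@](C)(C(O[Si](C)(C)C)[Si](C)(C)C)[C@@H]2[C@@H](O[Si](C)(C)C)CC1=C
F4 | step 8 | 18-(trimethylsilyl)-13,14,15,16-tetranorlabd-8(17)-ene-6α,12,18-triol | OCC[C@@H]1[C@@]2(C)CCC[C@@](C)(C(O)[Si](C)(C)C)[C@@H]2[C@@H](O)CC1=C
F5 | step 15 | tris(trimethylsilyl) ether of 22 | BrCC[C@@H]1[C@@]2(C)CCC[C@@](C)(CO[Si](C)(C)C)[C@@H]2[C@@H](O[Si](C)(C)C)C[C@@]1(C)O[Si](C)(C)C
F6 | step 15 | C12 alkylzinc bromide from F5 | Br[Zn]CC[C@@H]1[C@@]2(C)CCC[C@@](C)(CO[Si](C)(C)C)[C@@H]2[C@@H](O[Si](C)(C)C)C[C@@]1(C)O[Si](C)(C)C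
F7 | step 15 | tris(trimethylsilyl) ether of 32 | CC1=CC(=O)O[C@@H]1C/C=C(\C)CC[C@@H]1[C@@]2(C)CCC[C@@](C)(CO[Si](C)(C)C)[C@@H]2[C@@H](O[Si](C)(C)C)C[C@@]1(C)O[Si](C)(C)C
F8 | step 16 | 12-bromo-8α-hydroxy-13,14,15,16-tetranorlabdan-18,6α-olide | BrCC[C@@H]1[C@@]2(C)CCC[C@@]3(C)C(=O)O[C@H]([C@H]23)C[C@@]1(C)O
F9 | step 16 | 12-bromo-6α,8α-dihydroxy-13,14,15,16-tetranorlabdan-18-al | BrCC[C@@H]1[C@@]2(C)CCC[C@@](C)(C=O)[C@@H]2[C@@H](O)C[C@@]1(C)O
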